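**Retrosynthetic overview**
1. Target 16 ⇐ macrocyclic alcohol 14, by acetylation of C1–OH and release of the phenol from its acetate.
2. 14 ⇐ acyclic (2Z,6E)-4-aroyloxyfarnesal 11, by the C1–C11 bond. This is the farnesyl-to-humulyl 1,11-closure run as a reductive alkene–aldehyde cyclisation (H to C10, C11 to C1=O) that forms the eleven-membered ring and the C1 stereocentre together.
3. 11 ⇐ butenolide 6, which holds the Z-alkene and C4; it is opened as a Weinreb amide, aroylated on O4 and reduced.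
4. 6 ⇐ (R)-ketol 3 + Ph3P=C=C=O; 3 ⇐ (E)-geranylacetone 1 by proline-catalysed α-aminoxylation, which sets C4.
5. Ring order: butenolide (temporary, step 2), then the eleven-membered carbocycle (step 5).

Assumption: (E)-geranylacetone is bought isomerically pure; atoms are numbered along the farnesane chain (C1 = CH–OAc, C4 = CH–O-aroyl, C11 = CMe2), which makes the target (1R,2Z,4R,6E) with the two oxygens cis across the Z-alkene.

**Step 1**
Reactants: 1 ((E)-geranylacetone)
Product: 3 (3R,5E)-3-hydroxy-6,10-dimethylundeca-5,9-dien-2-one, via anilinooxy ketone 2 (not isolated)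
Conditions: PhNO (1 equiv, syringe pump), 1 (3 equiv), L-proline (20 mol %), DMSO, 20 °C; then CuSO4·5H2O (30 mol %), MeOH, 0 °C
Reagents that add atoms: nitrosobenzene, O=Nc1ccccc1
Why: Proline-catalysed enamine α-aminoxylation (O-selective nitroso aldol) occurs at the more substituted enamine of a methyl ketone, L-proline delivers oxygen to the face that gives (R) at C4, and the copper-catalysed N–O cleavage does not touch the stereocentre.

**Step 2**
Reactants: 3 (ketol); 4 ((triphenylphosphoranylidene)ketene)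
Product: 6 (5R)-5-[(2E)-3,7-dimethylocta-2,6-dien-1-yl]-4-methylfuran-2(5H)-one, via ylide ester 5 (not isolated)
Conditions: toluene, 90 °C
Reagents that add atoms: none
Why: Bestmann butenolide synthesis: the hydroxyl adds to the ketene ylide to give a stabilised ester ylide that closes by intramolecular Wittig reaction on the methyl ketone, so the ring fixes the Z geometry of C2=C3 and C4 is not involved.

**Step 3**
Reactants: 6 (butenolide); 7 (4-acetoxybenzoyl chloride)
Product: 9 (2Z,4R,6E)-1-[methoxy(methyl)amino]-3,7,11-trimethyl-1-oxododeca-2,6,10-trien-4-yl 4-acetoxybenzoate, via aluminium alkoxide 8 (not isolated)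
Conditions: MeNHOMe·HCl (1.5 equiv), AlMe3 (1.5 equiv), CH2Cl2, 0 → 20 °C; then pyridine, DMAP (0.2 equiv), 7 (2.5 equiv), 0 → 20 °C
Reagents that add atoms: N,O-dimethylhydroxylamine hydrochloride, CNOC.Cl
Why: Weinreb aminolysis of the lactone by the non-basic aluminium amide opens the ring with the Z-alkene and C4 unchanged, and acylating the alkoxide in the same flask (nucleophilic acyl substitution, DMAP catalysis) stops the hydroxy amide from closing back to the lactone.

**Step 4**
Reactants: 9 (Weinreb amide ester)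
Product: 11 (2Z,4R,6E)-3,7,11-trimethyl-1-oxododeca-2,6,10-trien-4-yl 4-acetoxybenzoate, via zirconium hemiaminal 10 (not isolated)
Conditions: Cp2Zr(H)Cl (1.4 equiv), THF, 20 °C, 20 min; then H2O
Reagents that add atoms: none
Why: Chemoselective amide-to-aldehyde reduction with Cp2Zr(H)Cl stops at the O-zirconated hemiaminal, which releases the Z-enal on work-up, while the two esters and the trisubstituted alkenes react much more slowly.

**Step 5**
Reactants: 11 (Z-enal)
Product: 14 (1R,2Z,4R,6E)-1-hydroxy-3,7,11,11-tetramethylcycloundeca-2,6-dien-4-yl 4-acetoxybenzoate, via alkylchromium 12 (not isolated), via phenylsilyl ether 13 (not isolated)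
Conditions: [N,N′-bis(3,5-di-tert-butylsalicylidene)-1,2-cyclohexanediaminato]cobalt, C36H52CoN2O2 (divalent cobalt, 20 mol %), CrCl3 (50 mol %), PhSiH3 (2.5 equiv), THF, 25 °C, 11 added by syringe pump over 20 h (final 0.02 M); then 1 M aq. citric acid
Reagents that add atoms: none
Why: Proposed new method: this is an intramolecular version of the known cobalt-hydride/chromium branch-selective reductive coupling of unactivated alkenes with aldehydes (hydrogen-atom-transfer radical–polar crossover with Nozaki–Hiyama–Kishi-type addition), in which the cobalt hydride made from the silane puts H on C10 of the least hindered and most electron-rich alkene (C6=C7 is more hindered and inductively deactivated by the homoallylic ester, the enal alkene is electron-poor), the tertiary C11 radical is captured by divalent chromium as 12 and adds 1,2 to the aldehyde, and C1 is set because A1,3 strain places C4–H in the alkene plane so that the C5–C11 tether lies on one face and reaches the same face of the s-trans formyl group, which gives the (1R) carbinol cis to the C4 ester before acidic work-up cleaves silyl ether 13.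

**Step 6**
Reactants: 14 (macrocyclic alcohol)
Product: 16 (1R,2Z,4R,6E)-1-acetoxy-3,7,11,11-tetramethylcycloundeca-2,6-dien-4-yl 4-hydroxybenzoate, via diacetate 15 (not isolated)
Conditions: Ac2O (5 equiv), DMAP (0.5 equiv), pyridine, 40 °C; then pyrrolidine (10 equiv), 0 °C, 30 min
Reagents that add atoms: acetic anhydride, CC(=O)OC(C)=O
Why: DMAP-catalysed acetylation of the hindered neopentyl allylic alcohol is followed by chemoselective aminolysis of the far more electrophilic aryl acetate, which leaves the alkyl acetate and the secondary benzoate intact and changes no stereocentre.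

**Compound list**
1 | (E)-geranylacetone, (5E)-6,10-dimethylundeca-5,9-dien-2-one | CC(=O)CC/C=C(\C)CCC=C(C)C | starting material
2 | (3R,5E)-6,10-dimethyl-3-[(phenylamino)oxy]undeca-5,9-dien-2-one | CC(=O)[C@H](ONc1ccccc1)C/C=C(\C)CCC=C(C)C | intermediate
3 | (3R,5E)-3-hydroxy-6,10-dimethylundeca-5,9-dien-2-one | CC(=O)[C@H](O)C/C=C(\C)CCC=C(C)C | intermediate
4 | (triphenylphosphoranylidene)ketene | O=C=C=P(c1ccccc1)(c1ccccc1)c1ccccc1 | starting material
5 | (3R,5E)-6,10-dimethyl-2-oxoundeca-5,9-dien-3-yl (triphenylphosphoranylidene)acetate | CC(=O)[C@H](OC(=O)C=P(c1ccccc1)(c1ccccc1)c1ccccc1)C/C=C(\C)CCC=C(C)C | intermediate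
6 | (5R)-5-[(2E)-3,7-dimethylocta-2,6-dien-1-yl]-4-methylfuran-2(5H)-one | O=C1C=C(C)[C@H](O1)C/C=C(\C)CCC=C(C)C | intermediate
7 | 4-acetoxybenzoyl chloride | CC(=O)Oc1ccc(cc1)C(Cl)=O | starting material
8 | chloro(methyl)aluminium alkoxide of (2Z,4R,6E)-4-hydroxy-N-methoxy-N,3,7,11-tetramethyldodeca-2,6,10-trienamide | CON(C)C(=O)/C=C(/C)[C@H](O[Al](C)Cl)C/C=C(\C)CCC=C(C)C | intermediate
9 | (2Z,4R,6E)-1-[methoxy(methyl)amino]-3,7,11-trimethyl-1-oxododeca-2,6,10-trien-4-yl 4-acetoxybenzoate | CON(C)C(=O)/C=C(/C)[C@H](OC(=O)c1ccc(OC(C)=O)cc1)C/C=C(\C)CCC=C(C)C | intermediate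
10 | O-[chlorobis(cyclopentadienyl)zirconio] hemiaminal of 9 at C1 (both C1 epimers) | CON(C)C(O[Zr](Cl)(C1C=CC=C1)C1C=CC=C1)/C=C(/C)[C@H](OC(=O)c1ccc(OC(C)=O)cc1)C/C=C(\C)CCC=C(C)C | intermediate
11 | (2Z,4R,6E)-3,7,11-trimethyl-1-oxododeca-2,6,10-trien-4-yl 4-acetoxybenzoate | O=C/C=C(/C)[C@H](OC(=O)c1ccc(OC(C)=O)cc1)C/C=C(\C)CCC=C(C)C | intermediate
12 | tertiary C11 alkylchromium dichloride from 11 (C10 now CH2, trivalent chromium on C11) | O=C/C=C(/C)[C@H](OC(=O)c1ccc(OC(C)=O)cc1)C/C=C(\C)CCCC(C)(C)[Cr](Cl)Cl | intermediate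
13 | phenylsilyl ether of 14 at O1 | c1ccccc1[SiH2]O[C@@H]1/C=C(/C)[C@H](OC(=O)c2ccc(OC(C)=O)cc2)C/C=C(\C)CCCC1(C)C | intermediate
14 | (1R,2Z,4R,6E)-1-hydroxy-3,7,11,11-tetramethylcycloundeca-2,6-dien-4-yl 4-acetoxybenzoate | O[C@@H]1/C=C(/C)[C@H](OC(=O)c2ccc(OC(C)=O)cc2)C/C=C(\C)CCCC1(C)C | intermediate
15 | (1R,2Z,4R,6E)-1-acetoxy-3,7,11,11-tetramethylcycloundeca-2,6-dien-4-yl 4-acetoxybenzoate | CC(=O)O[C@@H]1/C=C(/C)[C@H](OC(=O)c2ccc(OC(C)=O)cc2)C/C=C(\C)CCCC1(C)C | intermediate
16 | (1R,2Z,4R,6E)-1-acetoxy-3,7,11,11-tetramethylcycloundeca-2,6-dien-4-yl 4-hydroxybenzoate (CNP0246761.3) | CC(=O)O[C@@H]1/C=C(/C)[C@H](OC(=O)c2ccc(O)cc2)C/C=C(\C)CCCC1(C)C | target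

**Totals**
Total steps: 6. Longest linear sequence: 6 (1 → 16).

**Steps most likely to fail**

Step 5 (macrocyclisation). Hydrogen-atom transfer may also occur at C6=C7, which would lead to a seven-membered carbinol. The C11 radical may cyclise 6-endo onto C6=C7 before chromium captures it. The eleven-membered closure may be too slow, or the C1 epimer may be the wrong one. The fallback sets out from 11 and comes back at 14.
- Hydroxyselenation of 11 with N-(phenylseleno)phthalimide and water (cat. camphorsulfonic acid, aqueous MeCN, 0 °C) adds PhSe to C10 and OH to the tertiary C11 of the terminal alkene. This gives (2Z,4R,6E)-11-hydroxy-3,7,11-trimethyl-1-oxo-10-(phenylselanyl)dodeca-2,6-dien-4-yl 4-acetoxybenzoate F1.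
- Oxidation with H2O2/pyridine (THF, 0 °C) and syn-elimination away from the carbinol gives the tertiary allylic alcohol (2Z,4R,6E,9E)-11-hydroxy-3,7,11-trimethyl-1-oxododeca-2,6,9-trien-4-yl 4-acetoxybenzoate F2.
- PBr3/pyridine (Et2O, −20 °C) gives the transposed allylic bromide (2Z,4R,6E)-9-bromo-3,7,11-trimethyl-1-oxododeca-2,6,10-trien-4-yl 4-acetoxybenzoate F3.
- CrCl2 (divalent chromium, 5 equiv, THF, 25 °C, slow addition) closes the ring by a Nozaki–Hiyama-type allylation in which C11, the γ-carbon, adds to the aldehyde. This gives (1R,2Z,4R,6E,9E)-1-hydroxy-3,7,11,11-tetramethylcycloundeca-2,6,9-trien-4-yl 4-acetoxybenzoate F4.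
- Diimide (2-nitrobenzenesulfonylhydrazide, Et3N, CH2Cl2, 20 °C) reduces only the disubstituted C9=C10 alkene and gives 14.

Step 3 (aminolysis and acylation in one flask). The acid chloride may be consumed by Al–N or Al–Me groups, the hydroxy amide may relactonise, or C4 may erode through the dienolate. The fallback sets out from 6 and comes back at 11, leaving out 9.
- i-Bu2AlH (3 equiv, CH2Cl2, −78 → 0 °C) reduces the lactone to (2Z,4R,6E)-3,7,11-trimethyldodeca-2,6,10-triene-1,4-diol F5.
- TBSCl/imidazole (CH2Cl2, −20 °C) silylates only the primary allylic hydroxyl and gives (2Z,4R,6E)-1-(tert-butyldimethylsilyloxy)-3,7,11-trimethyldodeca-2,6,10-trien-4-ol F6.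
- Acylation with 7 (Et3N, DMAP, CH2Cl2) gives (2Z,4R,6E)-1-(tert-butyldimethylsilyloxy)-3,7,11-trimethyldodeca-2,6,10-trien-4-yl 4-acetoxybenzoate F7.
- HF·pyridine (THF, 0 °C) gives (2Z,4R,6E)-1-hydroxy-3,7,11-trimethyldodeca-2,6,10-trien-4-yl 4-acetoxybenzoate F8.
- F8 is oxidised at once with Dess–Martin periodinane/NaHCO3 to 11.

Step 1 (α-aminoxylation). Regioselectivity (methylene against methyl), N- against O-attack and conversion are less secure for a long-chain methyl ketone than for the small ketones on which the reaction type is established. The fallback sets out from 1 and comes back at 3.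
- Thermodynamic silylation (TMSCl, NaI, Et3N, MeCN, 20 °C) gives the internal enol ether trimethyl{[(2Z,5E)-6,10-dimethylundeca-2,5,9-trien-2-yl]oxy}silane F9.
- MeLi (THF, 0 °C) converts it into the regiodefined lithium (2Z,5E)-6,10-dimethylundeca-2,5,9-trien-2-olate F10.
- F10 is hydroxylated at −78 °C with an enantiopure (camphorsulfonyl)oxaziridine to give 3. The reagent is used as the enantiomer that delivers the (R)-ketol, and this should be confirmed on the first run.

**Further compounds**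
F1 | step 5 | (2Z,4R,6E)-11-hydroxy-3,7,11-trimethyl-1-oxo-10-(phenylselanyl)dodeca-2,6-dien-4-yl 4-acetoxybenzoate (C10 epimers) | O=C/C=C(/C)[C@H](OC(=O)c1ccc(OC(C)=O)cc1)C/C=C(\C)CCC([Se]c1ccccc1)C(C)(C)O
F2 | step 5 | (2Z,4R,6E,9E)-11-hydroxy-3,7,11-trimethyl-1-oxododeca-2,6,9-trien-4-yl 4-acetoxybenzoate | O=C/C=C(/C)[C@H](OC(=O)c1ccc(OC(C)=O)cc1)C/C=C(\C)C/C=C/C(C)(C)O
F3 | step 5 | (2Z,4R,6E)-9-bromo-3,7,11-trimethyl-1-oxododeca-2,6,10-trien-4-yl 4-acetoxybenzoate (C9 epimers) | O=C/C=C(/C)[C@H](OC(=O)c1ccc(OC(C)=O)cc1)C/C=C(\C)CC(Br)C=C(C)C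
F4 | step 5 | (1R,2Z,4R,6E,9E)-1-hydroxy-3,7,11,11-tetramethylcycloundeca-2,6,9-trien-4-yl 4-acetoxybenzoate | O[C@@H]1/C=C(/C)[C@H](OC(=O)c2ccc(OC(C)=O)cc2)C/C=C(\C)C/C=C/C1(C)C
F5 | step 3 | (2Z,4R,6E)-3,7,11-trimethyldodeca-2,6,10-triene-1,4-diol | OC/C=C(/C)[C@H](O)C/C=C(\C)CCC=C(C)C
F6 | step 3 | (2Z,4R,6E)-1-(tert-butyldimethylsilyloxy)-3,7,11-trimethyldodeca-2,6,10-trien-4-ol | CC(C)(C)[Si](C)(C)OC/C=C(/C)[C@H](O)C/C=C(\C)CCC=C(C)C
F7 | step 3 | (2Z,4R,6E)-1-(tert-butyldimethylsilyloxy)-3,7,11-trimethyldodeca-2,6,10-trien-4-yl 4-acetoxybenzoate | CC(C)(C)[Si](C)(C)OC/C=C(/C)[C@H](OC(=O)c1ccc(OC(C)=O)cc1)C/C=C(\C)CCC=C(C)C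
F8 | step 3 | (2Z,4R,6E)-1-hydroxy-3,7,11-trimethyldodeca-2,6,10-trien-4-yl 4-acetoxybenzoate | OC/C=C(/C)[C@H](OC(=O)c1ccc(OC(C)=O)cc1)C/C=C(\C)CCC=C(C)C
F9 | step 1 | trimethyl{[(2Z,5E)-6,10-dimethylundeca-2,5,9-trien-2-yl]oxy}silane | C/C(O[Si](C)(C)C)=C/C/C=C(\C)CCC=C(C)C
F10 | step 1 | lithium (2Z,5E)-6,10-dimethylundeca-2,5,9-trien-2-olate | C/C(O[Li])=C/C/C=C(\C)CCC=C(C)C
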